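**Retrosynthetic overview**

1. Scirpusin A 20 ⇐ global desilylation of 19 ⇐ Mizoroki–Heck coupling of aryl bromide 17 (C4–Br) with styrene 18.
2. The dihydrofuran ring of 17 (O1–C2–C3–C3a–C7a) ⇐ six-membered 1,3-benzoxazine 14 (O1–C2–N3–C4–C4a–C8a) by deletion of N3; the C2–C3 bond and both stereocentres arrive in this one ring contraction.
3. Enabling feature: C2 and C3 of the dihydrofuran ring are both benzylic and C2 also carries O1, so the C2–C3 bond can form by radical-pair collapse after N2 loss from an isodiazene. A nitrogen placed between them gives an N,O-acetal that assembles itself from amine 11 and aldehyde 12.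
4. 11 ⇐ diastereoselective addition of aryl Grignard 9 to tert-butanesulfinyl imine 7, which sets the future C3; C2 is then relayed from it in the oxazine (trans, allylic strain against C5–Br).
5. Ring order: the three arenes are bought; the oxazine ring forms transiently, the dihydrofuran ring forms from it by contraction, and the stilbene arm is attached last.

Key step: step 8

**Remarks**

- TIPS = triisopropylsilyl, TBS = tert-butyldimethylsilyl. The target is (2S,3S), 2,3-trans, in 2,3-dihydro-1-benzofuran numbering.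
- Assumption: the Grignard addition of step 6 is taken to follow the closed six-membered transition state with Mg on the sulfinyl oxygen, which from the (R)-sulfinimine gives the (S)-amine. Should the ortho acetal oxygen invert this sense, (S)-2-methylpropane-2-sulfinamide is used with no other change.
- "Anomeric amide" in step 8 is N-(benzyloxy)-N-(pivaloyloxy)-4-(trifluoromethyl)benzamide, O=C(c1ccc(C(F)(F)F)cc1)N(OCc1ccccc1)OC(=O)C(C)(C)C.

**Route**

Step 1
Reactants: 1 5-bromobenzene-1,3-diol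
Product: 3 2-bromo-4,6-dihydroxybenzaldehyde, via iminium chloride 2 (not isolated)
Conditions: POCl3, DMF, MeCN, 0 → 23 °C; then H2O, 50 °C
Reagents that add atoms: N,N-dimethylformamide CN(C)C=O; water O
Why: Vilsmeier–Haack formylation should take place at the ring carbon ortho to one OH and para to the other (next to Br), as in the formylation of orcinol, and hydrolysis of iminium 2 gives the aldehyde.

Step 2
Reactants: 3 2-bromo-4,6-dihydroxybenzaldehyde
Product: 4 2-bromo-6-hydroxy-4-(triisopropylsilyloxy)benzaldehyde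
Conditions: TIPSCl (1.05 equiv), imidazole, CH2Cl2/DMF, 0 °C
Reagents that add atoms: triisopropylsilyl chloride CC(C)[Si](Cl)(C(C)C)C(C)C
Why: Chemoselective O-silylation should take the free para-OH, because the ortho-OH is tied into a hydrogen bond to the formyl group and is shielded by it.

Step 3
Reactants: 4 2-bromo-6-hydroxy-4-(triisopropylsilyloxy)benzaldehyde
Product: 5 2-bromo-6-(methoxymethoxy)-4-(triisopropylsilyloxy)benzaldehyde
Conditions: MOMCl, i-Pr2NEt, CH2Cl2, 0 → 40 °C
Reagents that add atoms: chloromethyl methyl ether COCCl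
Why: O-alkylation of the remaining phenol with the reactive α-chloro ether gives the MOM ether, and the aryl TIPS ether and the aldehyde are inert to the amine base.

Step 4
Reactants: 5 2-bromo-6-(methoxymethoxy)-4-(triisopropylsilyloxy)benzaldehyde; 6 (R)-2-methylpropane-2-sulfinamide
Product: 7 (R,E)-N-[2-bromo-6-(methoxymethoxy)-4-(triisopropylsilyloxy)benzylidene]-2-methylpropane-2-sulfinamide
Conditions: Ti(OEt)4 (2 equiv), THF, 50 °C
Reagents that add atoms: none
Why: Titanium-mediated sulfinimine condensation, with Ti(OEt)4 as Lewis acid and water scavenger, should give the E-imine without touching the sulfur stereocentre.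

Step 5
Reactants: 1 5-bromobenzene-1,3-diol
Product: 8 1-bromo-3,5-bis(triisopropylsilyloxy)benzene
Conditions: TIPSCl (2.3 equiv), imidazole, DMF, 23 °C
Reagents that add atoms: triisopropylsilyl chloride CC(C)[Si](Cl)(C(C)C)C(C)C
Why: Exhaustive O-silylation of both phenols gives an aryl bromide that tolerates magnesium insertion and the later acid treatment.

Step 6
Reactants: 7 (R,E)-N-[2-bromo-6-(methoxymethoxy)-4-(triisopropylsilyloxy)benzylidene]-2-methylpropane-2-sulfinamide; 8 1-bromo-3,5-bis(triisopropylsilyloxy)benzene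
Product: 10 (R)-N-{(S)-[2-bromo-6-(methoxymethoxy)-4-(TIPSO)phenyl][3,5-bis(TIPSO)phenyl]methyl}-2-methylpropane-2-sulfinamide, via arylmagnesium bromide 9 (not isolated)
Conditions: 8, Mg, THF, 50 °C; then 7, CH2Cl2, −48 → 23 °C; H2O
Reagents that add atoms: none
Why: Diastereoselective 1,2-addition of an aryl Grignard reagent to a tert-butanesulfinyl aldimine in a non-coordinating solvent should pass through the closed chair transition state (Mg on the sulfinyl oxygen, tert-butyl equatorial) and deliver the aryl group to the face that gives the (S)-carbon, the future C3.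

Step 7
Reactants: 10 (R)-N-{(S)-[2-bromo-6-(methoxymethoxy)-4-(TIPSO)phenyl][3,5-bis(TIPSO)phenyl]methyl}-2-methylpropane-2-sulfinamide
Product: 11 2-{(S)-amino[3,5-bis(TIPSO)phenyl]methyl}-3-bromo-5-(TIPSO)phenol
Conditions: HCl (4 M in dioxane), MeOH, 0 → 23 °C; aq. NaHCO3
Reagents that add atoms: none
Why: Acid methanolysis should cleave the N–S bond and exchange the MOM acetal in one operation, while the acid-stable aryl TIPS ethers and the C–N stereocentre (held as the ammonium salt) stay intact.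

Step 8
Reactants: 11 2-{(S)-amino[3,5-bis(TIPSO)phenyl]methyl}-3-bromo-5-(TIPSO)phenol; 12 3,4-bis(tert-butyldimethylsilyloxy)benzaldehyde
Product: 17 (2S,3S)-4-bromo-2-[3,4-bis(TBSO)phenyl]-3-[3,5-bis(TIPSO)phenyl]-6-(TIPSO)-2,3-dihydro-1-benzofuran, via open-chain Schiff base 13 (not isolated), via 1,3-benzoxazine 14 (not isolated), via N-acyl-N-alkoxyhydrazine 15 (not isolated), via isodiazene 16 (not isolated)
Conditions: 4 Å MS, THF, 23 °C; then anomeric amide (1.5 equiv), 45 °C
Reagents that add atoms: none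
Why: Proposed new method: 11 and 12 should condense to Schiff base 13, whose phenol adds reversibly to the C=N carbon (6-endo-trig N,O-acetalisation, ring–chain tautomerism) to give oxazine 14; the ring N–H of 14 then attacks the amide nitrogen of the anomeric amide (pivalate leaves) to give 15, which rearranges with loss of benzyl 4-(trifluoromethyl)benzoate to isodiazene 16, and 16 expels N2 to leave a singlet radical pair at C2 and C4 that collapses to the C2–C3 bond of 17, so the six-membered O,N-ring contracts to the five-membered O-ring by recombination of two ring carbons across the deleted atom. The closest known reaction type is nitrogen deletion of secondary dibenzylic amines with this reagent, including the contraction of benzo-fused and 2-aryl cyclic amines, together with the stereoretentive contraction of cyclic 1,1-diazenes flanked by two substituted carbons; what is new is that the deleted nitrogen belongs to a cyclic N,O-acetal. C3 of 17 is the carbinamine carbon set in step 6, and C2 is the aminal carbon, which equilibrates through 13 and should settle trans to the C4 aryl because allylic strain against the peri C5–Br forces that aryl pseudoaxial while the C2 aryl stays pseudoequatorial. Both centres should then be carried over with retention, because the two radical centres are formed about 2.4 Å apart and couple faster than either can rotate, the peri bromine also hindering planarisation at C4. The step needs amination of the sp3 ring nitrogen in preference to the imine nitrogen and phenol of 13 (the secondary amine is the strongest nucleophile and the tautomeric equilibrium refills it) and N2 loss ahead of retro-[4+2] cleavage to an o-quinone methide, which the two benzylic, radical-stabilising carbons (one also α-oxygenated) should secure at 45 °C.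

Step 9
Reactants: 17 (2S,3S)-4-bromo-2-[3,4-bis(TBSO)phenyl]-3-[3,5-bis(TIPSO)phenyl]-6-(TIPSO)-2,3-dihydro-1-benzofuran; 18 tert-butyldimethyl(4-vinylphenoxy)silane
Product: 19 (2S,3S)-2-[3,4-bis(TBSO)phenyl]-3-[3,5-bis(TIPSO)phenyl]-4-{(E)-2-[4-(TBSO)phenyl]ethenyl}-6-(TIPSO)-2,3-dihydro-1-benzofuran
Conditions: Pd2(dba)3 (cat.), P(t-Bu)3 (cat.), Cy2NMe, 1,4-dioxane, 80 °C
Reagents that add atoms: none
Why: Mizoroki–Heck coupling with a bulky electron-rich phosphine should engage the hindered bromide and give the E-stilbene by syn-insertion and syn-β-hydride elimination, and the amine base leaves the silyl ethers and both stereocentres untouched.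

Step 10
Reactants: 19 (2S,3S)-2-[3,4-bis(TBSO)phenyl]-3-[3,5-bis(TIPSO)phenyl]-4-{(E)-2-[4-(TBSO)phenyl]ethenyl}-6-(TIPSO)-2,3-dihydro-1-benzofuran
Product: 20 scirpusin A
Conditions: TBAF, AcOH, THF, 0 → 23 °C, argon
Reagents that add atoms: none
Why: Fluoride-induced cleavage of all six aryl silyl ethers, buffered with acetic acid, should free the phenols without the strong acid that would cyclise the stilbene onto the resorcinol ring and without phenolate oxidation of the catechol.

**Compound list**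

1 | 5-bromobenzene-1,3-diol | Oc1cc(O)cc(Br)c1 | starting material
2 | N-[(2-bromo-4,6-dihydroxyphenyl)methylidene]-N-methylmethanaminium chloride | C[N+](C)=Cc1c(O)cc(O)cc1Br.[Cl-] | intermediate (not isolated)
3 | 2-bromo-4,6-dihydroxybenzaldehyde | O=Cc1c(O)cc(O)cc1Br | intermediate
4 | 2-bromo-6-hydroxy-4-(triisopropylsilyloxy)benzaldehyde | O=Cc1c(O)cc(O[Si](C(C)C)(C(C)C)C(C)C)cc1Br | intermediate
5 | 2-bromo-6-(methoxymethoxy)-4-(triisopropylsilyloxy)benzaldehyde | O=Cc1c(OCOC)cc(O[Si](C(C)C)(C(C)C)C(C)C)cc1Br | intermediate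
6 | (R)-2-methylpropane-2-sulfinamide | CC(C)(C)[S@@](=O)N | starting material
7 | (R,E)-N-[2-bromo-6-(methoxymethoxy)-4-(triisopropylsilyloxy)benzylidene]-2-methylpropane-2-sulfinamide | CC(C)(C)[S@@](=O)/N=C/c1c(OCOC)cc(O[Si](C(C)C)(C(C)C)C(C)C)cc1Br | intermediate
8 | 1-bromo-3,5-bis(triisopropylsilyloxy)benzene | Brc1cc(O[Si](C(C)C)(C(C)C)C(C)C)cc(O[Si](C(C)C)(C(C)C)C(C)C)c1 | intermediate
9 | [3,5-bis(triisopropylsilyloxy)phenyl]magnesium bromide | Br[Mg]c1cc(O[Si](C(C)C)(C(C)C)C(C)C)cc(O[Si](C(C)C)(C(C)C)C(C)C)c1 | intermediate (not isolated)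
10 | (R)-N-{(S)-[2-bromo-6-(methoxymethoxy)-4-(TIPSO)phenyl][3,5-bis(TIPSO)phenyl]methyl}-2-methylpropane-2-sulfinamide | CC(C)(C)[S@@](=O)N[C@@H](c1cc(O[Si](C(C)C)(C(C)C)C(C)C)cc(O[Si](C(C)C)(C(C)C)C(C)C)c1)c1c(OCOC)cc(O[Si](C(C)C)(C(C)C)C(C)C)cc1Br | intermediate
11 | 2-{(S)-amino[3,5-bis(TIPSO)phenyl]methyl}-3-bromo-5-(TIPSO)phenol | N[C@@H](c1cc(O[Si](C(C)C)(C(C)C)C(C)C)cc(O[Si](C(C)C)(C(C)C)C(C)C)c1)c1c(O)cc(O[Si](C(C)C)(C(C)C)C(C)C)cc1Br | intermediate
12 | 3,4-bis(tert-butyldimethylsilyloxy)benzaldehyde | O=Cc1ccc(O[Si](C)(C)C(C)(C)C)c(O[Si](C)(C)C(C)(C)C)c1 | starting material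
13 | 2-{(S)-[3,5-bis(TIPSO)phenyl]{[(E)-3,4-bis(TBSO)benzylidene]amino}methyl}-3-bromo-5-(TIPSO)phenol | CC(C)(C)[Si](C)(C)Oc1ccc(/C=N/[C@@H](c2cc(O[Si](C(C)C)(C(C)C)C(C)C)cc(O[Si](C(C)C)(C(C)C)C(C)C)c2)c2c(O)cc(O[Si](C(C)C)(C(C)C)C(C)C)cc2Br)cc1O[Si](C)(C)C(C)(C)C | intermediate (not isolated)
14 | (2R,4S)-5-bromo-2-[3,4-bis(TBSO)phenyl]-4-[3,5-bis(TIPSO)phenyl]-7-(TIPSO)-3,4-dihydro-2H-1,3-benzoxazine | Brc1cc(O[Si](C(C)C)(C(C)C)C(C)C)cc2c1[C@H](c1cc(O[Si](C(C)C)(C(C)C)C(C)C)cc(O[Si](C(C)C)(C(C)C)C(C)C)c1)N[C@@H](c1ccc(O[Si](C)(C)C(C)(C)C)c(O[Si](C)(C)C(C)(C)C)c1)O2 | intermediate (not isolated)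
15 | N-(benzyloxy)-N-[(2R,4S)-5-bromo-2-[3,4-bis(TBSO)phenyl]-4-[3,5-bis(TIPSO)phenyl]-7-(TIPSO)-2H-1,3-benzoxazin-3(4H)-yl]-4-(trifluoromethyl)benzamide | Brc1cc(O[Si](C(C)C)(C(C)C)C(C)C)cc2c1[C@H](c1cc(O[Si](C(C)C)(C(C)C)C(C)C)cc(O[Si](C(C)C)(C(C)C)C(C)C)c1)N(N(OCc1ccccc1)C(=O)c1ccc(C(F)(F)F)cc1)[C@@H](c1ccc(O[Si](C)(C)C(C)(C)C)c(O[Si](C)(C)C(C)(C)C)c1)O2 | intermediate (not isolated)
16 | isodiazene (1,1-diazene) at N3 of (2R,4S)-oxazine 14 | Brc1cc(O[Si](C(C)C)(C(C)C)C(C)C)cc2c1[C@H](c1cc(O[Si](C(C)C)(C(C)C)C(C)C)cc(O[Si](C(C)C)(C(C)C)C(C)C)c1)[N+](=[N-])[C@@H](c1ccc(O[Si](C)(C)C(C)(C)C)c(O[Si](C)(C)C(C)(C)C)c1)O2 | intermediate (not isolated)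
17 | (2S,3S)-4-bromo-2-[3,4-bis(TBSO)phenyl]-3-[3,5-bis(TIPSO)phenyl]-6-(TIPSO)-2,3-dihydro-1-benzofuran | Brc1cc(O[Si](C(C)C)(C(C)C)C(C)C)cc2c1[C@H](c1cc(O[Si](C(C)C)(C(C)C)C(C)C)cc(O[Si](C(C)C)(C(C)C)C(C)C)c1)[C@@H](c1ccc(O[Si](C)(C)C(C)(C)C)c(O[Si](C)(C)C(C)(C)C)c1)O2 | intermediate
18 | tert-butyldimethyl(4-vinylphenoxy)silane | C=Cc1ccc(O[Si](C)(C)C(C)(C)C)cc1 | starting material
19 | (2S,3S)-2-[3,4-bis(TBSO)phenyl]-3-[3,5-bis(TIPSO)phenyl]-4-{(E)-2-[4-(TBSO)phenyl]ethenyl}-6-(TIPSO)-2,3-dihydro-1-benzofuran | CC(C)(C)[Si](C)(C)Oc1ccc(/C=C/c2cc(O[Si](C(C)C)(C(C)C)C(C)C)cc3c2[C@H](c2cc(O[Si](C(C)C)(C(C)C)C(C)C)cc(O[Si](C(C)C)(C(C)C)C(C)C)c2)[C@@H](c2ccc(O[Si](C)(C)C(C)(C)C)c(O[Si](C)(C)C(C)(C)C)c2)O3)cc1 | intermediate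
20 | scirpusin A | Oc1ccc(/C=C/c2cc(O)cc3c2[C@H](c2cc(O)cc(O)c2)[C@@H](c2ccc(O)c(O)c2)O3)cc1 | target

**Step count and risks**

Total step count: 10. Longest linear sequence: 9 (steps 1–4 and 6–10, from 5-bromoresorcinol).

Steps most likely to fail:

1. Step 8 (Proposed new method). The amination may go to the imine nitrogen of the open tautomer instead of the ring nitrogen. The radical pair may lose its stereochemical memory by rotation before collapse, or the isodiazene may cleave by retro-[4+2] to an o-quinone methide, and either would erode the trans selectivity and the enantiopurity. The fallback sets out from compound 4 and comes back at compound 17, using the known o-quinone methide/sulfonium ylide [4+1] annulation. Addition of Grignard reagent 9 (2.2 equiv, THF, 0 °C) to 4 would give racemic 3-bromo-2-{[3,5-bis(TIPSO)phenyl](hydroxy)methyl}-5-(TIPSO)phenol F1. p-Toluenesulfinic acid in CH2Cl2 would convert it into 3-bromo-2-{[3,5-bis(TIPSO)phenyl](4-methylbenzenesulfonyl)methyl}-5-(TIPSO)phenol F2, a base-triggered o-quinone methide precursor. Aldehyde 12 would be reduced with NaBH4 to [3,4-bis(TBSO)phenyl]methanol F3, which with trans-2,5-dimethylthiolane and HBF4·OEt2 would give 1-[3,4-bis(TBSO)benzyl]-trans-2,5-dimethylthiolan-1-ium tetrafluoroborate F4. F2 and F4 with Cs2CO3 in CH2Cl2 would generate the o-quinone methide and the benzylic ylide, and conjugate addition followed by SN2 closure with loss of the sulfide should give trans-17. The enantiomer of the C2-symmetric sulfide that leads to (2S,3S) would be fixed in a trial run, and any residual minor enantiomer removed by crystallisation or chiral chromatography.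

2. Step 6. Chelation of magnesium by the ortho acetal oxygen may reverse or erode the facial selectivity, and addition to the di-ortho-substituted imine may be slow. The fallback sets out from compound 5 and comes back at compound 11, forming the C–H bond instead of the C–aryl bond. Grignard reagent 9 would add to 5 to give racemic [2-bromo-6-(methoxymethoxy)-4-(TIPSO)phenyl][3,5-bis(TIPSO)phenyl]methanol F5. Dess–Martin oxidation would give [2-bromo-6-(methoxymethoxy)-4-(TIPSO)phenyl][3,5-bis(TIPSO)phenyl]methanone F6. Condensation with 2-methylpropane-2-sulfinamide F9 of the handedness expected to deliver the (S)-amine (Ti(OEt)4, THF, 70 °C) would give (E)-N-{[2-bromo-6-(methoxymethoxy)-4-(TIPSO)phenyl][3,5-bis(TIPSO)phenyl]methylidene}-2-methylpropane-2-sulfinamide F7. Reduction with L-Selectride at −78 °C (open transition state) should give sulfinamide F10; if the first run delivers the epimer, NaBH4 (closed transition state) would be used instead. F10 would be cleaved to 11 as in step 7.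

3. Step 9. Oxidative addition and alkene insertion at the bromide flanked by the C3 diarylmethine may be sluggish, with hydrodebromination competing. The fallback sets out from compound 17 and comes back at compound 19. Stille coupling with tributyl(vinyl)stannane (Pd[P(t-Bu)3]2, toluene, 80 °C; neutral, small coupling partner) would give (2S,3S)-4-ethenyl-2-[3,4-bis(TBSO)phenyl]-3-[3,5-bis(TIPSO)phenyl]-6-(TIPSO)-2,3-dihydro-1-benzofuran F8. Cross-metathesis of F8 with an excess of 18 (second-generation Hoveyda–Grubbs catalyst, CH2Cl2, 40 °C) should give the E-stilbene 19, the hindered styrene F8 being slow to homodimerise.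

**Further compounds**

F1 | step 8 | 3-bromo-2-{[3,5-bis(TIPSO)phenyl](hydroxy)methyl}-5-(TIPSO)phenol (racemic) | OC(c1cc(O[Si](C(C)C)(C(C)C)C(C)C)cc(O[Si](C(C)C)(C(C)C)C(C)C)c1)c1c(O)cc(O[Si](C(C)C)(C(C)C)C(C)C)cc1Br
F2 | step 8 | 3-bromo-2-{[3,5-bis(TIPSO)phenyl](4-methylbenzenesulfonyl)methyl}-5-(TIPSO)phenol (racemic) | Cc1ccc(cc1)S(=O)(=O)C(c1cc(O[Si](C(C)C)(C(C)C)C(C)C)cc(O[Si](C(C)C)(C(C)C)C(C)C)c1)c1c(O)cc(O[Si](C(C)C)(C(C)C)C(C)C)cc1Br
F3 | step 8 | [3,4-bis(tert-butyldimethylsilyloxy)phenyl]methanol | OCc1ccc(O[Si](C)(C)C(C)(C)C)c(O[Si](C)(C)C(C)(C)C)c1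
F4 | step 8 | 1-[3,4-bis(TBSO)benzyl]-trans-2,5-dimethylthiolan-1-ium tetrafluoroborate (one enantiomer; thiolane stereocentres left unspecified in the SMILES) | CC1CCC(C)[S+]1Cc1ccc(O[Si](C)(C)C(C)(C)C)c(O[Si](C)(C)C(C)(C)C)c1.F[B-](F)(F)F
F5 | step 6 | [2-bromo-6-(methoxymethoxy)-4-(TIPSO)phenyl][3,5-bis(TIPSO)phenyl]methanol (racemic) | OC(c1cc(O[Si](C(C)C)(C(C)C)C(C)C)cc(O[Si](C(C)C)(C(C)C)C(C)C)c1)c1c(OCOC)cc(O[Si](C(C)C)(C(C)C)C(C)C)cc1Br
F6 | step 6 | [2-bromo-6-(methoxymethoxy)-4-(TIPSO)phenyl][3,5-bis(TIPSO)phenyl]methanone | O=C(c1cc(O[Si](C(C)C)(C(C)C)C(C)C)cc(O[Si](C(C)C)(C(C)C)C(C)C)c1)c1c(OCOC)cc(O[Si](C(C)C)(C(C)C)C(C)C)cc1Br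
F7 | step 6 | (E)-N-{[2-bromo-6-(methoxymethoxy)-4-(TIPSO)phenyl][3,5-bis(TIPSO)phenyl]methylidene}-2-methylpropane-2-sulfinamide (one enantiomer; sulfur stereocentre left unspecified in the SMILES of F7, F9 and F10) | CC(C)(C)S(=O)/N=C(/c1c(OCOC)cc(O[Si](C(C)C)(C(C)C)C(C)C)cc1Br)c1cc(O[Si](C(C)C)(C(C)C)C(C)C)cc(O[Si](C(C)C)(C(C)C)C(C)C)c1
F8 | step 9 | (2S,3S)-4-ethenyl-2-[3,4-bis(TBSO)phenyl]-3-[3,5-bis(TIPSO)phenyl]-6-(TIPSO)-2,3-dihydro-1-benzofuran | C=Cc1cc(O[Si](C(C)C)(C(C)C)C(C)C)cc2c1[C@H](c1cc(O[Si](C(C)C)(C(C)C)C(C)C)cc(O[Si](C(C)C)(C(C)C)C(C)C)c1)[C@@H](c1ccc(O[Si](C)(C)C(C)(C)C)c(O[Si](C)(C)C(C)(C)C)c1)O2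
F9 | step 6 | 2-methylpropane-2-sulfinamide (one enantiomer) | CC(C)(C)S(=O)N
F10 | step 6 | N-{(S)-[2-bromo-6-(methoxymethoxy)-4-(TIPSO)phenyl][3,5-bis(TIPSO)phenyl]methyl}-2-methylpropane-2-sulfinamide | CC(C)(C)S(=O)N[C@@H](c1cc(O[Si](C(C)C)(C(C)C)C(C)C)cc(O[Si](C(C)C)(C(C)C)C(C)C)c1)c1c(OCOC)cc(O[Si](C(C)C)(C(C)C)C(C)C)cc1Br
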